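**Plan**
Elemane numbering is used: ring carbons C5–C10, epoxide C1–C2 and methyl C14 on C10, aldehyde C3 on C4(=C15) attached to C5, lactone C12(=O)–O–C8 with C11(=C13) on C7.
Retrosynthesis: the enal, the free C9–OH, the α-methylene group, the C7–H and the epoxide are taken back to a butenolide-fused cyclohexane carrying a silyl ether, an acetonide and a C3 silyl ether; its C8–C9 and C5–C6 bonds are then cut together, a [3+3] disconnection into a furan aldehyde (fragment A: C6, C7, C8, C11, C12) and an aldehyde–allylsilane (fragment B: C9, C10, C5 and all other carbons).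
Enabling feature: C8(O)–C9(OH) is the γ-carbon/carbinol pair of a butenolide (vinylogous aldol retron) and C6(O)–C5–C4(=C15H2) is a homoallylic alcohol with an exocyclic methylene (allylsilane–aldehyde retron); in each fragment donor and acceptor carbon are 1,3-related, so the two carbonyl additions close the C5–C10 ring with the lactone ring already fused.
Forward: fragment A from dihydroxyacetone (3 steps), fragment B from diethyl (R)-malate (9 steps), one-flask annulation, then isobutyrate, epoxide, conjugate reduction with α-methylenation, desilylation and allylic oxidation.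
Stereochemistry: C1 from malate; C10 by two enolate alkylations anti to the C1 alkoxide; C9 by Felkin–Anh addition; C8 by equilibration; C5 and C6 in the chair-like ring closure; C7 by face-selective copper hydride addition.
Key step: step 14

Step 1
Reactants: 1 1,3-dihydroxyacetone dimer
Product: 3 4-(hydroxymethyl)furan-2(5H)-one, via hydroxy enoate 2 (not isolated)
Conditions: Ph3P=CHCO2Et, CH2Cl2, rt
Reagents that add atoms: ethyl (triphenylphosphoranylidene)acetate, CCOC(=O)C=P(c1ccccc1)(c1ccccc1)c1ccccc1
Why: Wittig olefination of the keto form gives an enoate in which one of the two hydroxymethyl groups is necessarily cis to the ester and lactonises to the butenolide.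

Step 2
Reactants: 3 4-(hydroxymethyl)furan-2(5H)-one
Product: 4 5-oxo-2,5-dihydrofuran-3-carbaldehyde
Conditions: MnO2, CH2Cl2, rt
Reagents that add atoms: none
Why: Allylic oxidation with MnO2 converts the primary allylic alcohol into the aldehyde without touching the lactone.

Step 3
Reactants: 4 5-oxo-2,5-dihydrofuran-3-carbaldehyde
Product: 5 5-[(tert-butyldimethylsilyl)oxy]furan-3-carbaldehyde (fragment A)
Conditions: TBSOTf, Et3N, CH2Cl2, 0 °C
Reagents that add atoms: tert-butyldimethylsilyl triflate, CC(C)(C)[Si](C)(C)OS(=O)(=O)C(F)(F)F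
Why: Soft enolisation (silyl dienol ether formation) removes the acidic γ-hydrogen and gives the aromatic 2-silyloxyfuran, whose aldehyde is a deactivated vinylogous formate.

Step 4
Reactants: 6 methyl 2-[bis(2,2,2-trifluoroethoxy)phosphoryl]acetate
Product: 7 methyl 2-[bis(2,2,2-trifluoroethoxy)phosphoryl]-3-(trimethylsilyl)propanoate
Conditions: NaH, DME, 0 °C; Me3SiCH2I, 70 °C
Reagents that add atoms: (iodomethyl)trimethylsilane, C[Si](C)(C)CI
Why: Enolate C-alkylation of the phosphonoacetate with the primary iodide gives the α-branched reagent needed for the Still–Gennari olefination.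

Step 5
Reactants: 8 diethyl (R)-malate
Product: 9 diethyl (2R,3S)-3-[(benzyloxy)methyl]-2-hydroxybutanedioate
Conditions: LiN(i-Pr)2 (2.2 equiv), THF, −78 to −20 °C; BnOCH2Cl, −78 °C
Reagents that add atoms: benzyl chloromethyl ether, ClCOCc1ccccc1
Why: Fráter–Seebach alkylation of the dilithio alkoxide–enolate brings the electrophile in anti to the alkoxide oxygen; this centre is made planar again in step 6.

Step 6
Reactants: 9 diethyl (2R,3S)-3-[(benzyloxy)methyl]-2-hydroxybutanedioate
Product: 10 diethyl (2R,3R)-3-[(benzyloxy)methyl]-2-hydroxy-3-methylbutanedioate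
Conditions: LiN(i-Pr)2 (2.5 equiv), THF–DMPU, −78 to −20 °C; MeI
Reagents that add atoms: iodomethane, CI
Why: A second Fráter–Seebach alkylation brings methyl in anti to the alkoxide so that the benzyloxymethyl arm ends syn, which fixes the quaternary centre (C10) relative to the malate carbinol (C1).

Step 7
Reactants: 10 diethyl (2R,3R)-3-[(benzyloxy)methyl]-2-hydroxy-3-methylbutanedioate
Product: 12 ethyl (2R)-3-(benzyloxy)-2-[(4R)-2,2-dimethyl-1,3-dioxolan-4-yl]-2-methylpropanoate, via diol ester 11 (not isolated)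
Conditions: BH3·SMe2, NaBH4 (5 mol%), THF, 0 °C to rt; MeOH; then Me2C(OMe)2, TsOH·H2O (cat.), acetone, rt
Reagents that add atoms: 2,2-dimethoxypropane, COC(C)(C)OC
Why: Hydroxyl-directed borane reduction touches only the ester next to the free hydroxyl, and the terminal 1,2-diol is trapped as the acetonide before it can lactonise onto the hindered quaternary ester.

Step 8
Reactants: 12 ethyl (2R)-3-(benzyloxy)-2-[(4R)-2,2-dimethyl-1,3-dioxolan-4-yl]-2-methylpropanoate
Product: 13 ethyl (2R)-2-[(4R)-2,2-dimethyl-1,3-dioxolan-4-yl]-3-hydroxy-2-methylpropanoate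
Conditions: H2 (1 atm), Pd/C, EtOH, rt
Reagents that add atoms: none
Why: Catalytic hydrogenolysis removes the benzyl ether at a stage where no alkene is present.

Step 9
Reactants: 13 ethyl (2R)-2-[(4R)-2,2-dimethyl-1,3-dioxolan-4-yl]-3-hydroxy-2-methylpropanoate
Product: 14 ethyl (2S)-2-[(4R)-2,2-dimethyl-1,3-dioxolan-4-yl]-2-methyl-3-oxopropanoate
Conditions: Dess–Martin periodinane, NaHCO3, CH2Cl2, 0 °C to rt
Reagents that add atoms: none
Why: Dess–Martin oxidation gives the aldehyde, which is non-enolisable because its α-carbon is quaternary.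

Step 10
Reactants: 14 ethyl (2S)-2-[(4R)-2,2-dimethyl-1,3-dioxolan-4-yl]-2-methyl-3-oxopropanoate; 7 methyl 2-[bis(2,2,2-trifluoroethoxy)phosphoryl]-3-(trimethylsilyl)propanoate
Product: 15 1-ethyl 5-methyl 2-[(4R)-2,2-dimethyl-1,3-dioxolan-4-yl]-2-methyl-4-[(trimethylsilyl)methyl]pent-3-enedioate (methyl ester cis to the quaternary carbon; quaternary carbon as in 14)
Conditions: KN(SiMe3)2, 18-crown-6, THF, −78 °C
Reagents that add atoms: none
Why: Still–Gennari olefination places the ester cis to the aldehyde-derived carbon under kinetic control, so that CH2SiMe3 ends trans to C10 as the ring closure of step 14 requires.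

Step 11
Reactants: 15 1-ethyl 5-methyl 2-[(4R)-2,2-dimethyl-1,3-dioxolan-4-yl]-2-methyl-4-[(trimethylsilyl)methyl]pent-3-enedioate
Product: 16 2-[(4R)-2,2-dimethyl-1,3-dioxolan-4-yl]-2-methyl-4-[(trimethylsilyl)methyl]pent-3-ene-1,5-diol (C5 hydroxymethyl cis to the quaternary carbon)
Conditions: i-Bu2AlH (6 equiv), CH2Cl2, −78 to 0 °C; Rochelle salt
Reagents that add atoms: none
Why: Ester reduction with i-Bu2AlH converts both esters into primary alcohols while acetonide and allylsilane are inert at low temperature.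

Step 12
Reactants: 16 2-[(4R)-2,2-dimethyl-1,3-dioxolan-4-yl]-2-methyl-4-[(trimethylsilyl)methyl]pent-3-ene-1,5-diol
Product: 17 5-[(tert-butyldiphenylsilyl)oxy]-2-[(4R)-2,2-dimethyl-1,3-dioxolan-4-yl]-2-methyl-4-[(trimethylsilyl)methyl]pent-3-en-1-ol
Conditions: TBDPSCl (1.05 equiv), imidazole, CH2Cl2, −20 °C
Reagents that add atoms: tert-butyl(chloro)diphenylsilane, CC(C)(C)[Si](Cl)(c1ccccc1)c1ccccc1
Why: Selective silylation: the bulky silyl chloride takes the allylic primary hydroxyl in preference to the neopentyl one next to the quaternary carbon.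

Step 13
Reactants: 17 5-[(tert-butyldiphenylsilyl)oxy]-2-[(4R)-2,2-dimethyl-1,3-dioxolan-4-yl]-2-methyl-4-[(trimethylsilyl)methyl]pent-3-en-1-ol
Product: 18 5-[(tert-butyldiphenylsilyl)oxy]-2-[(4R)-2,2-dimethyl-1,3-dioxolan-4-yl]-2-methyl-4-[(trimethylsilyl)methyl]pent-3-enal (fragment B)
Conditions: Dess–Martin periodinane, NaHCO3, CH2Cl2, 0 °C to rt
Reagents that add atoms: none
Why: Dess–Martin oxidation of the neopentyl alcohol gives a non-enolisable aldehyde that cannot be reached by its own allylsilane.

Step 14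
Reactants: 18 fragment B; 5 fragment A
Product: 21 7-[(tert-butyldimethylsilyl)oxy]-5-{3-[(tert-butyldiphenylsilyl)oxy]prop-1-en-2-yl}-6-[(4R)-2,2-dimethyl-1,3-dioxolan-4-yl]-4-hydroxy-6-methyl-5,6,7,7a-tetrahydro-1-benzofuran-2(4H)-one (positions 4/5/6/7/7a = C6/C5/C10/C9/C8; target configuration), via butenolide aldehyde 19 (not isolated), via cyclised trimethylsilyl ether 20 (not isolated)
Conditions: TBSOTf (5 mol%), 2,6-di-tert-butyl-4-methylpyridine (10 mol%), CH2Cl2, −78 °C then −20 °C; citric acid, MeOH, 0 °C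
Reagents that add atoms: none
Why: Proposed new method: a silyl triflate-catalysed intermolecular vinylogous Mukaiyama aldol of the 2-silyloxyfuran carbon C8 to the aldehyde C9 of 18 gives butenolide 19, in which the former vinylogous-formate aldehyde C6 has become an activated ene-aldehyde that the pendant allylsilane attacks at C5 in an intramolecular Hosomi–Sakurai reaction; the closest known reactions are the vinylogous Mukaiyama aldol of 2-silyloxyfurans and Lewis acid-promoted allylsilane–aldehyde cyclisations, which have not been combined as a [3+3] annulation. The carbocycle closes by 6-exo-trig attack of C5 on the C6 carbonyl through a chair-like open transition state with anti-SE2′ loss of silicon, which also creates the C4=C15 methylene. C9 is set by Felkin–Anh addition (dioxolanyl group antiperiplanar to the incoming furan carbon, methyl as the small group), and C8, the epimerisable γ-position of the butenolide, should equilibrate through the silyloxyfuran under the triflate–pyridine buffer so that only the epimer with the lactone oxygen equatorial and cis to O9 cyclises. C5 is set by allylic 1,3-strain (methyl eclipses the alkene, the bulky dioxolanyl group lies anti to the forming bond and becomes equatorial) and C6 by the s-trans ene-aldehyde–silyl complex, which places O6 axial and cis to the C5 substituent as in Lewis acid-promoted allylmetal–aldehyde ring closures. The step needs γ- rather than α-attack of the furan (favoured by the bulky silyl group on the neighbouring oxygen and by the neopentyl aldehyde) and reaction at the aldehyde of 18 before that of 5 (the furan aldehyde is deactivated until the first bond is made); the silicon of the allylsilane ends on O6 as a labile trimethylsilyl ether that the methanolic acid work-up removes while the tert-butyldimethylsilyl group stays on O9.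

Step 15
Reactants: 21 bicyclic butenolide alcohol
Product: 22 4-O-isobutyrate of 21 (2-methylpropanoate at C6)
Conditions: (i-PrCO)2O, DMAP, Et3N, CH2Cl2, rt
Reagents that add atoms: isobutyric anhydride, CC(C)C(=O)OC(=O)C(C)C
Why: DMAP-catalysed acylation esterifies the only free hydroxyl, the axial C6–OH.

Step 16
Reactants: 22 isobutyrate acetonide
Product: 23 diol of 22 (6-[(1R)-1,2-dihydroxyethyl] in place of the dioxolane)
Conditions: AcOH–THF–H2O (3:1:1), 45 °C
Reagents that add atoms: none
Why: Acetal hydrolysis removes the terminal acetonide while the hindered secondary silyl ether, the primary tert-butyldiphenylsilyl ether and the ester survive.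

Step 17
Reactants: 23 diol
Product: 24 epoxide (6-methyl-6-[(2R)-oxiran-2-yl] butenolide)
Conditions: PPh3, DIAD, PhMe, 0 to 60 °C
Reagents that add atoms: none
Why: Mitsunobu cyclodehydration activates the primary C2 hydroxyl and the C1 oxygen displaces it, so the epoxide forms with retention at the malate-derived C1.

Step 18
Reactants: 24 epoxy butenolide
Product: 26 Mannich base (3-[(dimethylamino)methyl] saturated trans-fused lactone; C11 epimers), via silyl ketene acetal 25 (not isolated)
Conditions: Cu(OAc)2·H2O (5 mol%), DTBM-SEGPHOS (matched enantiomer, 5.5 mol%), (EtO)2MeSiH, PhMe, 0 °C to rt; then Me2N=CH2+ I−, CH2Cl2, rt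
Reagents that add atoms: N,N-dimethylmethyleneiminium iodide (Eschenmoser's salt), C=[N+](C)C.[I-]
Why: Ligand-controlled copper hydride conjugate reduction should add hydride to C7 on the face opposite the axial C6 isobutyrate to give the trans-fused lactone, and the silyl ketene acetal is aminomethylated in a Mannich reaction, the C11 centre being lost in step 19.

Step 19
Reactants: 26 Mannich base
Product: 28 α-methylene lactone bis-silyl ether, via ammonium iodide 27 (not isolated)
Conditions: MeI, THF, rt; then NaHCO3, CH2Cl2–H2O, rt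
Reagents that add atoms: none
Why: Quaternisation and Hofmann-type β-elimination unveil the α-methylene lactone under conditions that spare epoxide and isobutyrate.

Step 20
Reactants: 28 α-methylene lactone bis-silyl ether
Product: 29 diol (C3–OH and C9–OH free)
Conditions: Bu4NF, AcOH (1:1), THF, 0 °C to rt
Reagents that add atoms: none
Why: Buffered fluoride desilylation cleaves both silyl ethers without forming a free C9 alkoxide that could open the neighbouring epoxide.

Step 21
Reactants: 29 diol
Product: 30 CNP0496100.1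
Conditions: MnO2, CH2Cl2, rt
Reagents that add atoms: none
Why: Chemoselective allylic oxidation converts only the primary allylic alcohol into the α-methylene aldehyde and leaves the secondary C9 hydroxyl, the epoxide and the lactone untouched.

**Compound list**
1 | 1,3-dihydroxyacetone dimer | OCC1(O)COC(O)(CO)CO1 | starting material
2 | ethyl 4-hydroxy-3-(hydroxymethyl)but-2-enoate | CCOC(=O)C=C(CO)CO | intermediate
3 | 4-(hydroxymethyl)furan-2(5H)-one | OCC1=CC(=O)OC1 | intermediate
4 | 5-oxo-2,5-dihydrofuran-3-carbaldehyde | O=CC1=CC(=O)OC1 | intermediate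
5 | 5-[(tert-butyldimethylsilyl)oxy]furan-3-carbaldehyde (fragment A) | O=Cc1coc(O[Si](C)(C)C(C)(C)C)c1 | intermediate
6 | methyl 2-[bis(2,2,2-trifluoroethoxy)phosphoryl]acetate | COC(=O)CP(=O)(OCC(F)(F)F)OCC(F)(F)F | starting material
7 | methyl 2-[bis(2,2,2-trifluoroethoxy)phosphoryl]-3-(trimethylsilyl)propanoate | COC(=O)C(C[Si](C)(C)C)P(=O)(OCC(F)(F)F)OCC(F)(F)F | intermediate
8 | diethyl (R)-malate | CCOC(=O)C[C@@H](O)C(=O)OCC | starting material
9 | diethyl (2R,3S)-3-[(benzyloxy)methyl]-2-hydroxybutanedioate | [C@H](COCc1ccccc1)([C@@H](O)C(=O)OCC)C(=O)OCC | intermediate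
10 | diethyl (2R,3R)-3-[(benzyloxy)methyl]-2-hydroxy-3-methylbutanedioate | C(c1ccccc1)OC[C@](C)([C@@H](O)C(=O)OCC)C(=O)OCC | intermediate
11 | ethyl (2R,3R)-2-[(benzyloxy)methyl]-3,4-dihydroxy-2-methylbutanoate | C(c1ccccc1)OC[C@](C)([C@@H](O)CO)C(=O)OCC | intermediate
12 | ethyl (2R)-3-(benzyloxy)-2-[(4R)-2,2-dimethyl-1,3-dioxolan-4-yl]-2-methylpropanoate | C(c1ccccc1)OC[C@](C)([C@@H]1COC(C)(C)O1)C(=O)OCC | intermediate
13 | ethyl (2R)-2-[(4R)-2,2-dimethyl-1,3-dioxolan-4-yl]-3-hydroxy-2-methylpropanoate | OC[C@](C)([C@@H]1COC(C)(C)O1)C(=O)OCC | intermediate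
14 | ethyl (2S)-2-[(4R)-2,2-dimethyl-1,3-dioxolan-4-yl]-2-methyl-3-oxopropanoate | O=C[C@](C)([C@@H]1COC(C)(C)O1)C(=O)OCC | intermediate
15 | 1-ethyl 5-methyl 2-[(4R)-2,2-dimethyl-1,3-dioxolan-4-yl]-2-methyl-4-[(trimethylsilyl)methyl]pent-3-enedioate (methyl ester cis to the quaternary carbon) | COC(=O)/C(C[Si](C)(C)C)=C\[C@](C)([C@@H]1COC(C)(C)O1)C(=O)OCC | intermediate
16 | 2-[(4R)-2,2-dimethyl-1,3-dioxolan-4-yl]-2-methyl-4-[(trimethylsilyl)methyl]pent-3-ene-1,5-diol | OC/C(C[Si](C)(C)C)=C\[C@](C)([C@@H]1COC(C)(C)O1)CO | intermediate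
17 | 5-O-tert-butyldiphenylsilyl ether of 16 | CC(C)(C)[Si](c1ccccc1)(c1ccccc1)OC/C(C[Si](C)(C)C)=C\[C@](C)([C@@H]1COC(C)(C)O1)CO | intermediate
18 | fragment B, aldehyde from 17 | CC(C)(C)[Si](c1ccccc1)(c1ccccc1)OC/C(C[Si](C)(C)C)=C\[C@](C)([C@@H]1COC(C)(C)O1)C=O | intermediate
19 | butenolide aldehyde (γ-adduct; C8–C9 formed, O9 silylated, C6 aldehyde free) | O=C1O[C@H](C(=C1)C=O)[C@@H](O[Si](C)(C)C(C)(C)C)[C@@](C)([C@@H]1COC(C)(C)O1)/C=C(/C[Si](C)(C)C)CO[Si](c1ccccc1)(c1ccccc1)C(C)(C)C | intermediate
20 | cyclised core as C6 trimethylsilyl ether | O=C1O[C@@H]2C(=C1)[C@@H](O[Si](C)(C)C)[C@@H](C(=C)CO[Si](c1ccccc1)(c1ccccc1)C(C)(C)C)[C@](C)([C@@H]1COC(C)(C)O1)[C@@H]2O[Si](C)(C)C(C)(C)C | intermediate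
21 | bicyclic butenolide core, C6–OH free, C9–OTBS | O=C1O[C@@H]2C(=C1)[C@@H](O)[C@@H](C(=C)CO[Si](c1ccccc1)(c1ccccc1)C(C)(C)C)[C@](C)([C@@H]1COC(C)(C)O1)[C@@H]2O[Si](C)(C)C(C)(C)C | intermediate
22 | C6 isobutyrate of 21 | O=C1O[C@@H]2C(=C1)[C@@H](OC(=O)C(C)C)[C@@H](C(=C)CO[Si](c1ccccc1)(c1ccccc1)C(C)(C)C)[C@](C)([C@@H]1COC(C)(C)O1)[C@@H]2O[Si](C)(C)C(C)(C)C | intermediate
23 | C1,C2-diol from 22 | O=C1O[C@@H]2C(=C1)[C@@H](OC(=O)C(C)C)[C@@H](C(=C)CO[Si](c1ccccc1)(c1ccccc1)C(C)(C)C)[C@](C)([C@@H](O)CO)[C@@H]2O[Si](C)(C)C(C)(C)C | intermediate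
24 | epoxy butenolide | O=C1O[C@@H]2C(=C1)[C@@H](OC(=O)C(C)C)[C@@H](C(=C)CO[Si](c1ccccc1)(c1ccccc1)C(C)(C)C)[C@](C)([C@@H]1CO1)[C@@H]2O[Si](C)(C)C(C)(C)C | intermediate
25 | diethoxy(methyl)silyl ketene acetal of the reduced lactone | C1=C(O[Si](C)(OCC)OCC)O[C@@H]2[C@@H]1[C@@H](OC(=O)C(C)C)[C@@H](C(=C)CO[Si](c1ccccc1)(c1ccccc1)C(C)(C)C)[C@](C)([C@@H]1CO1)[C@@H]2O[Si](C)(C)C(C)(C)C | intermediate
26 | Mannich base (C11 epimers) | CN(C)CC1C(=O)O[C@@H]2[C@@H]1[C@@H](OC(=O)C(C)C)[C@@H](C(=C)CO[Si](c1ccccc1)(c1ccccc1)C(C)(C)C)[C@](C)([C@@H]1CO1)[C@@H]2O[Si](C)(C)C(C)(C)C | intermediate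
27 | trimethylammonium iodide of 26 | C[N+](C)(C)CC1C(=O)O[C@@H]2[C@@H]1[C@@H](OC(=O)C(C)C)[C@@H](C(=C)CO[Si](c1ccccc1)(c1ccccc1)C(C)(C)C)[C@](C)([C@@H]1CO1)[C@@H]2O[Si](C)(C)C(C)(C)C.[I-] | intermediate
28 | α-methylene lactone bis-silyl ether | C=C1C(=O)O[C@@H]2[C@@H]1[C@@H](OC(=O)C(C)C)[C@@H](C(=C)CO[Si](c1ccccc1)(c1ccccc1)C(C)(C)C)[C@](C)([C@@H]1CO1)[C@@H]2O[Si](C)(C)C(C)(C)C | intermediate
29 | diol (C3–OH, C9–OH) | C=C1C(=O)O[C@@H]2[C@@H]1[C@@H](OC(=O)C(C)C)[C@@H](C(=C)CO)[C@](C)([C@@H]1CO1)[C@@H]2O | intermediate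
30 | CNP0496100.1 | C=C1C(=O)O[C@@H]2[C@@H]1[C@@H](OC(=O)C(C)C)[C@@H](C(=C)C=O)[C@](C)([C@@H]1CO1)[C@@H]2O | target

**Count and risks**
Total step count: 21. Longest linear sequence: 17 steps (steps 5–13, 14, 15–21, from diethyl (R)-malate).

Step 14 (proposed new method). What may go wrong: α- instead of γ-attack of the formyl-substituted silyloxyfuran, poor facial selectivity at C9 (the dioxolanyl and alkenyl groups compete for the antiperiplanar position), slow C8 equilibration, or ring closure before or without the first bond.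

Step 18. What may go wrong: hydride delivery to the wrong face of C7 (cis-fused lactone), sluggish reduction of the β,β-disubstituted butenolide, or incomplete aminomethylation.

Step 17. What may go wrong: slow cyclodehydration next to the quaternary carbon, or elimination of the activated primary oxygen. Fallback from 23, returning at 24: Bu2SnO-catalysed tosylation (TsCl, Et3N) gives the primary tosylate F1, and DBU then closes the epoxide by intramolecular displacement with retention at C1.

**Further compounds**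
F1 | step 17 | primary tosylate of diol 23 | O=C1O[C@@H]2C(=C1)[C@@H](OC(=O)C(C)C)[C@@H](C(=C)CO[Si](c1ccccc1)(c1ccccc1)C(C)(C)C)[C@](C)([C@@H](O)COS(=O)(=O)c1ccc(C)cc1)[C@@H]2O[Si](C)(C)C(C)(C)C
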